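## Analysis of the target

8-Prenylkaempferol (23) is a flavonol: benzo ring A (C4a, C5 to C8, C8a) is fused to pyranone ring C (O1, C2, C3, C4), with a 4-hydroxyphenyl ring B on C2 and hydroxyls on C3, C5 and C7. It has no stereocentre and no double-bond geometry to set, so the problem is one of regiochemistry and functional-group tolerance. Ring A is a fully differentiated phloroglucinol: its oxygens are O1 on C8a, the chelated hydroxyl on C5 and the hydroxyl on C7, and the prenyl group on C8 lies between C8a and C7. The prenyl alkene is the most sensitive function: under acid it adds the neighbouring O7–H to give a dimethyldihydropyran, and it excludes hydrogenolysis, strong Lewis acids, carbenes and electrophilic oxidants. The 3-hydroxypyranone is degraded as its anion in air, and the electron-rich ring A is easily over-substituted. The real difficulty is that in a symmetrical phloroglucinol precursor the oxygens that become O1 and O5 are equivalent, so C-prenylation or pyranone closure gives 6- and 8-prenyl isomers. The strategy rests on C8a(–O1), C8 and C7(–O) being three contiguous ring A atoms that a ring synthesis can deliver with their substituents in place. If the oxygens on C8a, C7 and C5 arrive as a free hydroxyl, a silyl ether and a benzyl-type ether, the pyranone can only be built through O1 and C4a, and the prenyl position is decided before ring C exists.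

## Retrosynthetic reasoning

Protecting groups. Target 23 is traced to the 7-O-silyl flavonol 22 (O7–Si cleavage) and 22 to the fully protected flavone 21 (cleavage of the two acetals on O3 and O4′ and of the 4-methoxybenzyl ether on O5). The silyl group is removed last because O7 is the only oxygen that can add across the prenyl double bond. Keeping it silylated while acid is present removes that pathway, and the final desilylation needs no strong acid.

Ring C. Flavone 21 is opened at O1–C2 to diketone 20, and the C2–C3 bond of 20 is traced to an intramolecular acyl transfer in aryl ester 19. Ester 19 is cut at its ester C–O bond into ketone 15 and acid 18. These cuts bring ring B in at the acid oxidation level and O3 in already protected, so no oxidation of a finished flavone is needed next to the prenyl group. The forward closure must occur while O5 is still etherified, so that O1 is the only nucleophilic oxygen. Acid 18 comes from 16 by O-alkylation.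

Acyl side chain. Ketone 15 is traced to carbinol 14 (adjustment of oxidation level) and 14 to salicylaldehyde 13 by cutting C3–C4 (addition of a protected hydroxymethyl anion equivalent). Aldehyde 13 comes from phenol 12 by cutting C4–C4a. The forward formylation has to be ortho-specific; because the other ortho position of 12 carries the prenyl group, it can only occur at C4a.

Ring A, the key disconnection. Phenol 12 is cut at C8a–C8, C6–C7 and C8a–C4a into cyclobutenone 3 and siloxyalkyne 7. Ring A is cut here and not at the prenyl–C8 bond because a ring synthesis fixes the prenyl carbon between the carbon that becomes C8a and the silyloxy carbon by the polarity of the two partners, not by a contest between directing groups. The forward cascade (through 8, 9, 10 and 11) must give one regioisomer and must tolerate the prenyl alkene and the benzyl ether.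

Partners. Cyclobutenone 3 is cut at its enol ether C–O bond into the ethoxy analogue 1 and alcohol 2 (alkoxy exchange). Siloxyalkyne 7 is cut at O–Si to ynolate 6, which comes from ester 4 through enolate 5 by a one-carbon homologation with 1,2-shift of the prenyl-bearing carbon. Each partner is one step from purchased material.

## Alternatives that were turned down

Alternative 1: The pyranone is cut at C2–C3 and C3–C4, removing C3 as a carbene carbon and leaving the five-membered benzofuranone A1. In the forward direction the enolate of A1 would take up a dihalocarbene at its enolate double bond, and the cyclopropane alkoxide would open with loss of halide to the 3-bromochromone A2. The bromide would then be exchanged for hydroxyl.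
- For: A1 is reachable by standard benzofuranone chemistry, ring C is made in one operation, and no hindered ester or diketone is needed. Between ring A and the flavone skeleton it is shorter than the chosen route.
- Against: dihalocarbenes add readily to electron-rich trisubstituted alkenes, so the prenyl group of A1 competes with the enolate. The C3–Br to C3–OH exchange on A2 adds at least two steps. The central problem is untouched, because the prenyl group of A1 still has to be placed on a ring with two equivalent ortho oxygens.
- Comparison: this ring expansion is untested on 2-aryl enolates of this kind, whereas the chosen key step belongs to a known reaction family. The chosen route settles the prenyl position while ring A is made and then uses classical pyranone chemistry.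

Alternative 2: Ring A is disconnected from a finished pyranone at C5–C6, C7–C8 and C4a–C5, giving the pyranonyl diazo ketone A3 and the C-silylated siloxyalkyne A4. Irradiation of A3 would trigger a Wolff rearrangement to a pyranonyl ketene. This would add to A4 in a [2+2] cycloaddition, and ring opening with 6π closure would give A5 (O5 free, O7 silylated, a removable silyl group on C6).
- For: the prenyl carbon is part of A3, so C8 is unambiguous. Rings B and C are complete before the key step, and A5 is only desilylations and acetal cleavage away from 23. In convergence and in the number of steps after the key step it is stronger than the chosen route.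
- Against: the diazo carbon of A3 carries a CH2 group, and such diazo ketones lose material to 1,2-hydride shift (enone formation) in competition with the Wolff rearrangement. The 4-pyranone chromophore absorbs in the same region and has its own photochemistry. A4, with silicon at both ends, is prone to isomerise to a bis-silylketene. A3 needs a de novo synthesis of a 2-aryl-3-alkoxy-4-pyranone with an acyl group on C6, then diazo transfer, which is longer than everything the chosen route needs before its key step.
- Comparison: the uncertain step would be run late, on the most valuable material. The chosen route runs the same pericyclic cascade thermally on two small partners, each made in one step, so a failure costs little.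

Alternative 3: The pyranone is cut at C3–C4 and O1–C8a. The lithium enolate of the ring B ketone A6 would be C-acylated by the ring A acyl imidazole A7. On warming, the enolate oxygen of the diketone would displace the fluorine on C8a to give A8.
- For: both bond formations are well-known types (Claisen acylation, intramolecular nucleophilic aromatic substitution of an ortho-fluoro aryl ketone). The fluorine is activated by the ortho carbonyl, and the two acetal oxygens are meta to it. The fluorine marks the future O1, so the 8-prenyl pattern is unambiguous, and ring C closes in the pot that joins the two halves. In precedent for the key step and in convergence it is stronger than the chosen route.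
- Against: A7 is a hexasubstituted arene that would need three successive directed metalations of a fluoroarene with two acetal oxygens. The site between the two oxygens competes with the sites next to fluorine, hence the silyl blocking group on C6, which costs one step to install and a protodesilylation at the end next to the prenyl group. Prenylation of an aryl metal needs copper to suppress allylic transposition. The carbonyl of A7 is flanked by fluorine and an acetal oxygen and is hindered towards an enolate that can also be O-acylated. In A8 all hydroxyls carry the same acetal, so O7 is set free next to the prenyl group under acid.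
- Comparison: the step count is comparable. The chosen route offers in its place a substitution pattern set by ring construction, no blocking group, and three chemically distinct oxygens, which lets O7 stay protected through the acid step.

Key step: step 3

Remark on the chemistry: intermediates 9, 14 and 20 each have one stereocentre, are formed as racemates and lose it before 23; compounds 1, 2, 4 and 16 and the reagents named in the steps are taken as purchasable.

## Route

Step 1
Reactants: 1 3-ethoxycyclobut-2-en-1-one; 2 (4-methoxyphenyl)methanol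
Product: 3 3-[(4-methoxyphenyl)methoxy]cyclobut-2-en-1-one
Conditions: pyridinium 4-toluenesulfonate (5 mol%), PhMe, 50 °C, 150 mbar (ethanol removed)
Reagents that add atoms: none
Why: Acid-catalysed alkoxy exchange of a vinylogous ester: the alcohol adds to C3 of the protonated enone and ethanol is lost. Removing ethanol drives the equilibrium, and the weak pyridinium acid spares the benzylic alcohol.

Step 2
Reactants: 4 ethyl 4-methylpent-3-enoate
Product: 7 triisopropyl[(5-methylhex-4-en-1-yn-1-yl)oxy]silane, via dibromoenolate 5 (not isolated), via lithium ynolate 6 (not isolated)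
Conditions: CH2Br2, lithium 2,2,6,6-tetramethylpiperidide, THF, −78 °C; add 4; LiN(SiMe3)2, −78 °C; n-BuLi, −78 °C → rt; i-Pr3SiCl, −78 → 0 °C
Reagents that add atoms: dibromomethane, BrCBr; chlorotri(propan-2-yl)silane, CC(C)[Si](Cl)(C(C)C)C(C)C
Why: Kowalski ester homologation: LiCHBr2 adds to the ester, the amide base turns the adduct into enolate 5, and bromine–lithium exchange triggers the 1,2-shift of the prenyl-bearing carbon to ynolate 6. The bulky chlorosilane silylates 6 on oxygen, which is the established route to triisopropylsilyl ynol ethers.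

Step 3
Reactants: 3 3-[(4-methoxyphenyl)methoxy]cyclobut-2-en-1-one; 7 triisopropyl[(5-methylhex-4-en-1-yn-1-yl)oxy]silane
Product: 12 5-[(4-methoxyphenyl)methoxy]-2-(3-methylbut-2-en-1-yl)-3-[(triisopropylsilyl)oxy]phenol, via vinylketene 8 (not isolated), via vinylcyclobutenone 9 (not isolated), via dienylketene 10 (not isolated), via cyclohexadienone 11 (not isolated)
Conditions: 7 (1.3 equiv), PhMe (0.5 M), Ar, sealed tube, 80 °C then 115 °C
Reagents that add atoms: none
Why: This is a Danheiser benzannulation, and the closest known reaction type is the cyclobutenone–siloxyalkyne route to resorcinol monosilyl ethers. Thermal 4π electrocyclic opening of 3 gives vinylketene 8, whose ketene double bond adds to the ynol ether in a [2+2] cycloaddition to give the four-membered ring of 9. The step needs the ketene carbonyl carbon to bond to the prenyl-bearing alkyne carbon; the oxygen lone pair of the ynol ether makes that carbon the nucleophilic terminus and the ketene carbonyl carbon is the electrophile, so C8a–C8 and C6–C7 form in this sense. Reversible 4π opening of 9 gives dienylketene 10, and the isomer with the ketene and the alkoxyvinyl group cis closes ring A by a thermally allowed disrotatory 6π electrocyclisation (C8a–C4a) to dienone 11, which aromatises by proton shift. The only stereocentre formed, C4 of 9, is racemic and is erased on ring opening, so no stereocontrol is required. The former ketone oxygen ends as the free hydroxyl next to the prenyl group, the alkyne oxygen as the silyl ether and the enol ether oxygen as the 4-methoxybenzyl ether, so the three oxygens of ring A are told apart without a protecting-group step. The slight excess of 7 limits acylation of the product phenol by 8.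

Step 4
Reactants: 12 5-[(4-methoxyphenyl)methoxy]-2-(3-methylbut-2-en-1-yl)-3-[(triisopropylsilyl)oxy]phenol
Product: 13 2-hydroxy-6-[(4-methoxyphenyl)methoxy]-3-(3-methylbut-2-en-1-yl)-4-[(triisopropylsilyl)oxy]benzaldehyde
Conditions: MgCl2 (anhydrous), Et3N, (CH2O)n, MeCN, 75 °C; cold 0.5 M HCl work-up
Reagents that add atoms: formaldehyde (as paraformaldehyde), C=O
Why: Casnati–Skattebøl ortho-formylation: the magnesium phenoxide delivers formaldehyde to the ortho carbon through a chelate, and a second formaldehyde oxidises the benzylic alkoxide by hydride transfer. The other ortho position carries the prenyl group, so only C4a can react, and the position between the two ether oxygens is not reached by this chelate-controlled process.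

Step 5
Reactants: 13 2-hydroxy-6-[(4-methoxyphenyl)methoxy]-3-(3-methylbut-2-en-1-yl)-4-[(triisopropylsilyl)oxy]benzaldehyde
Product: 14 2-[1-hydroxy-2-(methoxymethoxy)ethyl]-3-[(4-methoxyphenyl)methoxy]-6-(3-methylbut-2-en-1-yl)-5-[(triisopropylsilyl)oxy]phenol (racemic)
Conditions: Bu3SnCH2OCH2OMe (2.5 equiv), n-BuLi, THF, −78 °C; add 13, −78 °C; aq NH4Cl; crude product used at once
Reagents that add atoms: tributyl[(methoxymethoxy)methyl]stannane, CCCC[Sn](CCCC)(CCCC)COCOC
Why: Tin–lithium exchange gives the α-alkoxymethyllithium, a hydroxymethyl anion equivalent. The first equivalent deprotonates the phenol and the second adds to the aldehyde; the carbinol centre is formed racemic and is removed in step 6.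

Step 6
Reactants: 14 2-[1-hydroxy-2-(methoxymethoxy)ethyl]-3-[(4-methoxyphenyl)methoxy]-6-(3-methylbut-2-en-1-yl)-5-[(triisopropylsilyl)oxy]phenol
Product: 15 1-{2-hydroxy-6-[(4-methoxyphenyl)methoxy]-3-(3-methylbut-2-en-1-yl)-4-[(triisopropylsilyl)oxy]phenyl}-2-(methoxymethoxy)ethan-1-one
Conditions: MnO2 (activated, excess), CH2Cl2, rt
Reagents that add atoms: none
Why: MnO2 oxidises benzylic alcohols selectively and is a standard reagent for turning ortho-hydroxybenzyl alcohols into ortho-hydroxyaryl ketones. The ethers, the acetal and the prenyl alkene are inert to it, and the product is stabilised by the hydrogen bond between phenol and ketone.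

Step 7
Reactants: 16 4-hydroxybenzoic acid
Product: 18 4-(methoxymethoxy)benzoic acid, via methoxymethyl ester 17 (not isolated)
Conditions: MeOCH2Cl (2.5 equiv), i-Pr2NEt, CH2Cl2, 0 °C → rt; concentrate; 2 M NaOH, MeOH/THF, rt; 1 M HCl to pH 3, 0 °C
Reagents that add atoms: chloro(methoxy)methane, COCCl
Why: Phenol and carboxylate are both O-alkylated by the chloromethyl ether. Hydroxide then cleaves only the acyloxymethyl ester, which is far more labile than the aryl acetal.

Step 8
Reactants: 15 1-{2-hydroxy-6-[(4-methoxyphenyl)methoxy]-3-(3-methylbut-2-en-1-yl)-4-[(triisopropylsilyl)oxy]phenyl}-2-(methoxymethoxy)ethan-1-one; 18 4-(methoxymethoxy)benzoic acid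
Product: 19 2-[2-(methoxymethoxy)acetyl]-3-[(4-methoxyphenyl)methoxy]-6-(3-methylbut-2-en-1-yl)-5-[(triisopropylsilyl)oxy]phenyl 4-(methoxymethoxy)benzoate
Conditions: DCC, DMAP (0.3 equiv), CH2Cl2, 0 °C → rt
Reagents that add atoms: none
Why: Steglich esterification: the acylpyridinium formed from the O-acylisourea acylates the hindered, hydrogen-bonded phenol under neutral conditions. This avoids making an acid chloride from 18, whose acetal would be endangered by hydrogen chloride.

Step 9
Reactants: 19 2-[2-(methoxymethoxy)acetyl]-3-[(4-methoxyphenyl)methoxy]-6-(3-methylbut-2-en-1-yl)-5-[(triisopropylsilyl)oxy]phenyl 4-(methoxymethoxy)benzoate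
Product: 21 3-(methoxymethoxy)-5-[(4-methoxyphenyl)methoxy]-2-[4-(methoxymethoxy)phenyl]-8-(3-methylbut-2-en-1-yl)-7-[(triisopropylsilyl)oxy]-4H-chromen-4-one, via diketone 20 (not isolated)
Conditions: LiN(SiMe3)2 (3 equiv), THF, −78 → 0 °C; AcOH; then 10-camphorsulfonic acid (0.1 equiv), 4 Å MS, CH2Cl2, rt
Reagents that add atoms: none
Why: Baker–Venkataraman rearrangement: the ketone enolate attacks the neighbouring aryl ester through a six-membered transition state to give diketone 20 (C2–C3 bond). Catalytic sulfonic acid in an aprotic solvent then closes O1–C2 through the hemiketal and dehydrates it to the pyranone. O1 is the only free hydroxyl because O5 is still a 4-methoxybenzyl ether, so only the 8-prenyl isomer can form, and the mild acid is chosen so that this ether, the acetals and the silyl ether survive.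

Step 10
Reactants: 21 3-(methoxymethoxy)-5-[(4-methoxyphenyl)methoxy]-2-[4-(methoxymethoxy)phenyl]-8-(3-methylbut-2-en-1-yl)-7-[(triisopropylsilyl)oxy]-4H-chromen-4-one
Product: 22 3,5-dihydroxy-2-(4-hydroxyphenyl)-8-(3-methylbut-2-en-1-yl)-7-[(triisopropylsilyl)oxy]-4H-chromen-4-one
Conditions: 1 M HCl in MeOH/THF (4:1), 45 °C
Reagents that add atoms: none
Why: Acid-catalysed acetal exchange with methanol removes both methoxymethyl groups and solvolyses the 4-methoxybenzyl ether on O5, whose oxygen is a good leaving group because of the peri carbonyl; the solvent traps the benzyl cation. The bulky silyl ether on O7 should persist, so no hydroxyl stands next to the prenyl group while acid is present.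

Step 11
Reactants: 22 3,5-dihydroxy-2-(4-hydroxyphenyl)-8-(3-methylbut-2-en-1-yl)-7-[(triisopropylsilyl)oxy]-4H-chromen-4-one
Product: 23 3,5,7-trihydroxy-2-(4-hydroxyphenyl)-8-(3-methylbut-2-en-1-yl)-4H-chromen-4-one (8-prenylkaempferol)
Conditions: Bu4NF (1.2 equiv), AcOH (1.5 equiv), THF, 0 °C → rt
Reagents that add atoms: none
Why: Fluoride cleaves the aryl silyl ether, which is a vinylogous silyl ester of the C4 carbonyl and therefore labile. The acetic acid buffer keeps the flavonol out of its air-sensitive anionic form, and nothing acidic enough to protonate the prenyl alkene is present.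

## Compound list

1 | 3-ethoxycyclobut-2-en-1-one | CCOC1=CC(=O)C1 | starting material
2 | (4-methoxyphenyl)methanol | COc1ccc(CO)cc1 | starting material
3 | 3-[(4-methoxyphenyl)methoxy]cyclobut-2-en-1-one | COc1ccc(COC2=CC(=O)C2)cc1 | intermediate
4 | ethyl 4-methylpent-3-enoate | CCOC(=O)CC=C(C)C | starting material
5 | lithium 1,1-dibromo-5-methylhexa-1,4-dien-2-olate | [Li+].[O-]C(CC=C(C)C)=C(Br)Br | intermediate (not isolated)
6 | lithium 5-methylhex-4-en-1-yn-1-olate | [Li+].[O-]C#CCC=C(C)C | intermediate (not isolated)
7 | triisopropyl[(5-methylhex-4-en-1-yn-1-yl)oxy]silane | CC(C)=CCC#CO[Si](C(C)C)(C(C)C)C(C)C | intermediate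
8 | 3-[(4-methoxyphenyl)methoxy]buta-1,3-dien-1-one | C=C(OCc1ccc(OC)cc1)C=C=O | intermediate (not isolated)
9 | 4-{1-[(4-methoxyphenyl)methoxy]ethenyl}-2-(3-methylbut-2-en-1-yl)-3-[(triisopropylsilyl)oxy]cyclobut-2-en-1-one (racemic) | C=C(OCc1ccc(OC)cc1)C1C(=O)C(CC=C(C)C)=C1O[Si](C(C)C)(C(C)C)C(C)C | intermediate (not isolated)
10 | (3E)-5-[(4-methoxyphenyl)methoxy]-2-(3-methylbut-2-en-1-yl)-3-[(triisopropylsilyl)oxy]hexa-1,3,5-trien-1-one | O=C=C(CC=C(C)C)/C(O[Si](C(C)C)(C(C)C)C(C)C)=C\C(=C)OCc1ccc(OC)cc1 | intermediate (not isolated)
11 | 5-[(4-methoxyphenyl)methoxy]-2-(3-methylbut-2-en-1-yl)-3-[(triisopropylsilyl)oxy]cyclohexa-2,4-dien-1-one | O=C1CC(OCc2ccc(OC)cc2)=CC(O[Si](C(C)C)(C(C)C)C(C)C)=C1CC=C(C)C | intermediate (not isolated)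
12 | 5-[(4-methoxyphenyl)methoxy]-2-(3-methylbut-2-en-1-yl)-3-[(triisopropylsilyl)oxy]phenol | CC(C)=CCc1c(O)cc(OCc2ccc(OC)cc2)cc1O[Si](C(C)C)(C(C)C)C(C)C | intermediate
13 | 2-hydroxy-6-[(4-methoxyphenyl)methoxy]-3-(3-methylbut-2-en-1-yl)-4-[(triisopropylsilyl)oxy]benzaldehyde | CC(C)=CCc1c(O)c(C=O)c(OCc2ccc(OC)cc2)cc1O[Si](C(C)C)(C(C)C)C(C)C | intermediate
14 | 2-[1-hydroxy-2-(methoxymethoxy)ethyl]-3-[(4-methoxyphenyl)methoxy]-6-(3-methylbut-2-en-1-yl)-5-[(triisopropylsilyl)oxy]phenol (racemic) | CC(C)=CCc1c(O)c(C(O)COCOC)c(OCc2ccc(OC)cc2)cc1O[Si](C(C)C)(C(C)C)C(C)C | intermediate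
15 | 1-{2-hydroxy-6-[(4-methoxyphenyl)methoxy]-3-(3-methylbut-2-en-1-yl)-4-[(triisopropylsilyl)oxy]phenyl}-2-(methoxymethoxy)ethan-1-one | CC(C)=CCc1c(O)c(C(=O)COCOC)c(OCc2ccc(OC)cc2)cc1O[Si](C(C)C)(C(C)C)C(C)C | intermediate
16 | 4-hydroxybenzoic acid | OC(=O)c1ccc(O)cc1 | starting material
17 | methoxymethyl 4-(methoxymethoxy)benzoate | COCOC(=O)c1ccc(OCOC)cc1 | intermediate (not isolated)
18 | 4-(methoxymethoxy)benzoic acid | COCOc1ccc(C(=O)O)cc1 | intermediate
19 | 2-[2-(methoxymethoxy)acetyl]-3-[(4-methoxyphenyl)methoxy]-6-(3-methylbut-2-en-1-yl)-5-[(triisopropylsilyl)oxy]phenyl 4-(methoxymethoxy)benzoate | CC(C)=CCc1c(OC(=O)c2ccc(OCOC)cc2)c(C(=O)COCOC)c(OCc2ccc(OC)cc2)cc1O[Si](C(C)C)(C(C)C)C(C)C | intermediate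
20 | 1-{2-hydroxy-6-[(4-methoxyphenyl)methoxy]-3-(3-methylbut-2-en-1-yl)-4-[(triisopropylsilyl)oxy]phenyl}-2-(methoxymethoxy)-3-[4-(methoxymethoxy)phenyl]propane-1,3-dione (racemic) | CC(C)=CCc1c(O)c(C(=O)C(OCOC)C(=O)c2ccc(OCOC)cc2)c(OCc2ccc(OC)cc2)cc1O[Si](C(C)C)(C(C)C)C(C)C | intermediate (not isolated)
21 | 3-(methoxymethoxy)-5-[(4-methoxyphenyl)methoxy]-2-[4-(methoxymethoxy)phenyl]-8-(3-methylbut-2-en-1-yl)-7-[(triisopropylsilyl)oxy]-4H-chromen-4-one | CC(C)=CCc1c(O[Si](C(C)C)(C(C)C)C(C)C)cc(OCc2ccc(OC)cc2)c2c(=O)c(OCOC)c(-c3ccc(OCOC)cc3)oc12 | intermediate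
22 | 3,5-dihydroxy-2-(4-hydroxyphenyl)-8-(3-methylbut-2-en-1-yl)-7-[(triisopropylsilyl)oxy]-4H-chromen-4-one | CC(C)=CCc1c(O[Si](C(C)C)(C(C)C)C(C)C)cc(O)c2c(=O)c(O)c(-c3ccc(O)cc3)oc12 | intermediate
23 | 3,5,7-trihydroxy-2-(4-hydroxyphenyl)-8-(3-methylbut-2-en-1-yl)-4H-chromen-4-one (8-prenylkaempferol) | CC(C)=CCc1c(O)cc(O)c2c(=O)c(O)c(-c3ccc(O)cc3)oc12 | target

## Step count and least certain steps

Total: 11 steps. Longest linear sequence: 9 steps (steps 2, 3, 4, 5, 6, 8, 9, 10, 11; steps 1 and 7 are one-step side branches).

Step 3 (key step). The 3-alkoxy enone of 3 is a stabilised vinylogous ester, so its 4π opening may be slow. It may then need temperatures at which 7 isomerises to a silylketene or at which the product phenol is acylated by 8. The fallback generates 8 at room temperature from an acid chloride instead of a cyclobutenone. It sets out from 2 and 7 and comes back to the route at 8, which goes on through 9 to 12.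
- Alcohol 2 is exchanged into purchased ethyl (E)-3-ethoxybut-2-enoate (pyridinium 4-toluenesulfonate, toluene, removal of ethanol) to give ethyl (E)-3-[(4-methoxyphenyl)methoxy]but-2-enoate F1.
- LiOH in THF/water should give (E)-3-[(4-methoxyphenyl)methoxy]but-2-enoic acid F2.
- 1-Chloro-N,N,2-trimethylprop-1-en-1-amine in CH2Cl2 should convert F2 under neutral conditions into (E)-3-[(4-methoxyphenyl)methoxy]but-2-enoyl chloride F3.
- Slow addition of Et3N to F3 and 7 in toluene at room temperature should give 8 by 1,4-dehydrochlorination. The ynol ether traps 8 as 9, and warming to 80 °C completes the cascade to 12.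

Step 2. The α-CH2 of 4 is activated by both the ester and the alkene, so deprotonation by LiCHBr2 may compete with addition, and the skipped enyne may isomerise under the excess base. The fallback makes the ynolate by oxidation of an acetylide. It sets out from 4 and comes back at 6.
- i-Bu2AlH in CH2Cl2 at −78 °C should give 4-methylpent-3-enal F4.
- CBr4 and PPh3 at 0 °C should give 1,1-dibromo-5-methylhexa-1,4-diene F5.
- n-BuLi (2 equiv) in THF at −78 °C should give lithium 5-methylhex-4-en-1-yn-1-ide F6.
- LiOOt-Bu (from t-BuOOH and LiN(SiMe3)2), −78 → 0 °C, should oxidise F6 to ynolate 6, which is silylated as in step 2 to give 7.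

Step 6. The electron-rich ortho-hydroxybenzyl alcohol 14 may ionise to an ortho-quinone methide by loss of water during handling or on the oxidant surface, and the free phenol may be over-oxidised. The fallback masks the phenol before the carbinol is made. It sets out from 13 and comes back at 15.
- Allyl bromide and K2CO3 in acetone should give 6-[(4-methoxyphenyl)methoxy]-3-(3-methylbut-2-en-1-yl)-2-(prop-2-en-1-yloxy)-4-[(triisopropylsilyl)oxy]benzaldehyde F7.
- The α-alkoxymethyllithium of step 5 (1.2 equiv now suffices) should give 2-(methoxymethoxy)-1-{6-[(4-methoxyphenyl)methoxy]-3-(3-methylbut-2-en-1-yl)-2-(prop-2-en-1-yloxy)-4-[(triisopropylsilyl)oxy]phenyl}ethan-1-ol F8.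
- Dess–Martin periodinane with NaHCO3 should give 2-(methoxymethoxy)-1-{6-[(4-methoxyphenyl)methoxy]-3-(3-methylbut-2-en-1-yl)-2-(prop-2-en-1-yloxy)-4-[(triisopropylsilyl)oxy]phenyl}ethan-1-one F9.
- Pd(PPh3)4 (zerovalent palladium) and morpholine in THF should remove the allyl group under neutral conditions to give 15.

Step 10. Solvolysis of the 4-methoxybenzyl ether may be slow relative to loss of the silyl group from O7. Acid-catalysed addition of O7–H or of methanol across the prenyl double bond could then compete. The fallback removes the benzyl ether oxidatively, so that acid is needed only briefly for the two acetals. It sets out from 21 and comes back at 22.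
- DDQ in CH2Cl2/pH 7 buffer at 0 °C should give 5-hydroxy-3-(methoxymethoxy)-2-[4-(methoxymethoxy)phenyl]-8-(3-methylbut-2-en-1-yl)-7-[(triisopropylsilyl)oxy]-4H-chromen-4-one F10. No free phenol stands ortho to the prenyl group at this stage.
- A short treatment of F10 with dilute HCl in methanol should give 22.

## Further compounds

F1 | step 3 | ethyl (E)-3-[(4-methoxyphenyl)methoxy]but-2-enoate | CCOC(=O)/C=C(\C)OCc1ccc(OC)cc1
F2 | step 3 | (E)-3-[(4-methoxyphenyl)methoxy]but-2-enoic acid | OC(=O)/C=C(\C)OCc1ccc(OC)cc1
F3 | step 3 | (E)-3-[(4-methoxyphenyl)methoxy]but-2-enoyl chloride | ClC(=O)/C=C(\C)OCc1ccc(OC)cc1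
F4 | step 2 | 4-methylpent-3-enal | CC(C)=CCC=O
F5 | step 2 | 1,1-dibromo-5-methylhexa-1,4-diene | CC(C)=CCC=C(Br)Br
F6 | step 2 | lithium 5-methylhex-4-en-1-yn-1-ide | [Li]C#CCC=C(C)C
F7 | step 6 | 6-[(4-methoxyphenyl)methoxy]-3-(3-methylbut-2-en-1-yl)-2-(prop-2-en-1-yloxy)-4-[(triisopropylsilyl)oxy]benzaldehyde | CC(C)=CCc1c(OCC=C)c(C=O)c(OCc2ccc(OC)cc2)cc1O[Si](C(C)C)(C(C)C)C(C)C
F8 | step 6 | 2-(methoxymethoxy)-1-{6-[(4-methoxyphenyl)methoxy]-3-(3-methylbut-2-en-1-yl)-2-(prop-2-en-1-yloxy)-4-[(triisopropylsilyl)oxy]phenyl}ethan-1-ol (racemic) | CC(C)=CCc1c(OCC=C)c(C(O)COCOC)c(OCc2ccc(OC)cc2)cc1O[Si](C(C)C)(C(C)C)C(C)C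
F9 | step 6 | 2-(methoxymethoxy)-1-{6-[(4-methoxyphenyl)methoxy]-3-(3-methylbut-2-en-1-yl)-2-(prop-2-en-1-yloxy)-4-[(triisopropylsilyl)oxy]phenyl}ethan-1-one | CC(C)=CCc1c(OCC=C)c(C(=O)COCOC)c(OCc2ccc(OC)cc2)cc1O[Si](C(C)C)(C(C)C)C(C)C
F10 | step 10 | 5-hydroxy-3-(methoxymethoxy)-2-[4-(methoxymethoxy)phenyl]-8-(3-methylbut-2-en-1-yl)-7-[(triisopropylsilyl)oxy]-4H-chromen-4-one | CC(C)=CCc1c(O[Si](C(C)C)(C(C)C)C(C)C)cc(O)c2c(=O)c(OCOC)c(-c3ccc(OCOC)cc3)oc12
A1 | alternative 1 | 4,6-bis(methoxymethoxy)-2-[4-(methoxymethoxy)phenyl]-7-(3-methylbut-2-en-1-yl)-1-benzofuran-3(2H)-one (racemic) | CC(C)=CCc1c(OCOC)cc(OCOC)c2C(=O)C(c3ccc(OCOC)cc3)Oc12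
A2 | alternative 1 | 3-bromo-5,7-bis(methoxymethoxy)-2-[4-(methoxymethoxy)phenyl]-8-(3-methylbut-2-en-1-yl)-4H-chromen-4-one | CC(C)=CCc1c(OCOC)cc(OCOC)c2c(=O)c(Br)c(-c3ccc(OCOC)cc3)oc12
A3 | alternative 2 | 6-(2-diazo-5-methylhex-4-enoyl)-3-(methoxymethoxy)-2-[4-(methoxymethoxy)phenyl]-4H-pyran-4-one | CC(C)=CCC(=[N+]=[N-])C(=O)c1cc(=O)c(OCOC)c(-c2ccc(OCOC)cc2)o1
A4 | alternative 2 | triisopropyl{[(trimethylsilyl)ethynyl]oxy}silane | C[Si](C)(C)C#CO[Si](C(C)C)(C(C)C)C(C)C
A5 | alternative 2 | 5-hydroxy-3-(methoxymethoxy)-2-[4-(methoxymethoxy)phenyl]-8-(3-methylbut-2-en-1-yl)-7-[(triisopropylsilyl)oxy]-6-(trimethylsilyl)-4H-chromen-4-one | CC(C)=CCc1c(O[Si](C(C)C)(C(C)C)C(C)C)c([Si](C)(C)C)c(O)c2c(=O)c(OCOC)c(-c3ccc(OCOC)cc3)oc12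
A6 | alternative 3 | 2-(methoxymethoxy)-1-[4-(methoxymethoxy)phenyl]ethan-1-one | COCOCC(=O)c1ccc(OCOC)cc1
A7 | alternative 3 | [2-fluoro-4,6-bis(methoxymethoxy)-3-(3-methylbut-2-en-1-yl)-5-(trimethylsilyl)phenyl](1H-imidazol-1-yl)methanone | CC(C)=CCc1c(F)c(C(=O)n2ccnc2)c(OCOC)c([Si](C)(C)C)c1OCOC
A8 | alternative 3 | 3,5,7-tris(methoxymethoxy)-2-[4-(methoxymethoxy)phenyl]-8-(3-methylbut-2-en-1-yl)-6-(trimethylsilyl)-4H-chromen-4-one | CC(C)=CCc1c(OCOC)c([Si](C)(C)C)c(OCOC)c2c(=O)c(OCOC)c(-c3ccc(OCOC)cc3)oc12
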